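**Assumptions (one line):** (R)-2-methylbutanoic acid is bought (the target SMILES encodes the (R)-acyl group), and the sense of induction of the Josiphos ligand (step 1) and of the (S,S)-controller (step 7) is as stated; the antipodal ligand or controller is used if the first batch shows the opposite sense.

Atom labels used below follow benzofuranone numbering of the target: O-1, C-2 (C=O), C-3 (=CH2), C-3a, C-4 (O-acyl), C-5 (side chain), C-6 (CH3), C-7 (CH2), C-7a (CH–O).

## Retrosynthetic overview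

1. Target 15 ← silyl ether 14 ← acyclic allenyl aldehyde 13 by one hetero-Pauson–Khand [2+2+1] cyclocarbonylation (CO): C-3a–C-7a closes the cyclohexene, then O-1–C-2–C-3 closes the α-methylene lactone in the same catalytic cycle.
2. 13 ← (S)-allenyl carbinol 10 (reagent-controlled allenylation of Z-enal 9, sets C-4) + (R)-2-methylbutanoic acid 11.
3. The tetrasubstituted Z-alkene (C-5=C-6) ← chelation-controlled Z-enol triflate 6 of β-keto ester 5 + Negishi coupling that brings C-7/C-7a as a dioxolane.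
4. 5 ← C-acetylation of ester 4 ← copper-catalysed asymmetric 1,4-addition of a silyloxypropyl Grignard reagent to methyl crotonate (sets the side-chain stereocentre).
5. No ring exists before step 10; the carbocycle and the lactone both form there, and C-3a/C-7a are set relative to C-4.

## Route

Step 1
Reactants: 1 methyl (E)-but-2-enoate; 2 (3-bromopropoxy)(tert-butyl)dimethylsilane
Product: 4 methyl (3S)-6-[(tert-butyldimethylsilyl)oxy]-3-methylhexanoate, via Grignard reagent 3 (not isolated)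
Conditions: 2, Mg, Et2O; then 1, CuBr·SMe2 (5 mol %), (R)-1-[(S_p)-2-(diphenylphosphino)ferrocenyl]ethyldicyclohexylphosphine (Josiphos, 6 mol %), t-BuOMe, −75 °C; H2O quench
Reagents that add atoms: none
Why: Copper/Josiphos-catalysed asymmetric conjugate addition of a Grignard reagent to an enoate; the chiral copper complex adds the alkyl group to one face of the crotonate and so sets the (S) methyl-bearing centre that becomes the side-chain CH of the target.

Step 2
Reactants: 4 methyl (3S)-6-[(tert-butyldimethylsilyl)oxy]-3-methylhexanoate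
Product: 5 methyl (3S)-2-acetyl-6-[(tert-butyldimethylsilyl)oxy]-3-methylhexanoate (C-2 epimer mixture)
Conditions: LiN(i-Pr)2 (1.1 equiv), THF, −78 °C; N-methoxy-N-methylacetamide, −78 → −20 °C; H2O
Reagents that add atoms: N-methoxy-N-methylacetamide, CC(=O)N(C)OC
Why: Crossed Claisen-type C-acylation of the lithium ester enolate by a Weinreb amide, whose chelated tetrahedral adduct stops over-reaction; the new C-2 centre does not matter because it becomes sp2 in step 3.

Step 3
Reactants: 5 methyl (3S)-2-acetyl-6-[(tert-butyldimethylsilyl)oxy]-3-methylhexanoate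
Product: 6 methyl (2Z)-2-[(2S)-5-[(tert-butyldimethylsilyl)oxy]pentan-2-yl]-3-{[(trifluoromethyl)sulfonyl]oxy}but-2-enoate
Conditions: Tf2O (1.5 equiv), saturated aq. LiOH, toluene, 5 °C
Reagents that add atoms: trifluoromethanesulfonic anhydride, O=S(=O)(OS(=O)(=O)C(F)(F)F)C(F)(F)F
Why: Chelation-controlled stereoselective enol triflation; O-sulfonylation of the lithium-chelated enolate puts OTf cis to the ester, which fixes the geometry of the future ring alkene.

Step 4
Reactants: 6 methyl (2Z)-2-[(2S)-5-[(tert-butyldimethylsilyl)oxy]pentan-2-yl]-3-{[(trifluoromethyl)sulfonyl]oxy}but-2-enoate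
Product: 7 methyl (2Z)-2-[(2S)-5-[(tert-butyldimethylsilyl)oxy]pentan-2-yl]-4-(1,3-dioxolan-2-yl)-3-methylbut-2-enoate
Conditions: (1,3-dioxolan-2-ylmethyl)zinc bromide (1.5 equiv), PdCl2(dppf) (5 mol %), THF, 50 °C
Reagents that add atoms: (1,3-dioxolan-2-ylmethyl)zinc bromide, Br[Zn]CC1OCCO1
Why: Negishi sp2–sp3 cross-coupling proceeds with retention of alkene geometry (dppf disfavours β-hydride elimination), so the masked C-7/C-7a arm ends up cis to the ester carbon that becomes C-4.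

Step 5
Reactants: 7 methyl (2Z)-2-[(2S)-5-[(tert-butyldimethylsilyl)oxy]pentan-2-yl]-4-(1,3-dioxolan-2-yl)-3-methylbut-2-enoate
Product: 8 (2Z)-2-[(2S)-5-[(tert-butyldimethylsilyl)oxy]pentan-2-yl]-4-(1,3-dioxolan-2-yl)-3-methylbut-2-en-1-ol
Conditions: i-Bu2AlH (2.5 equiv), CH2Cl2, −78 °C; aq. KNaC4H4O6 (potassium sodium tartrate)
Reagents that add atoms: none
Why: Hydride 1,2-reduction of the conjugated ester to the allylic alcohol; the acetal and silyl ether are inert and the alkene geometry is untouched.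

Step 6
Reactants: 8 (2Z)-2-[(2S)-5-[(tert-butyldimethylsilyl)oxy]pentan-2-yl]-4-(1,3-dioxolan-2-yl)-3-methylbut-2-en-1-ol
Product: 9 (2Z)-2-[(2S)-5-[(tert-butyldimethylsilyl)oxy]pentan-2-yl]-4-(1,3-dioxolan-2-yl)-3-methylbut-2-enal
Conditions: MnO2 (15 equiv), CH2Cl2, 20 °C, dark; used at once
Reagents that add atoms: none
Why: Neutral allylic oxidation with MnO2 gives the enal without acid or base that could scramble the Z geometry through the dienol.

Step 7
Reactants: 9 (2Z)-2-[(2S)-5-[(tert-butyldimethylsilyl)oxy]pentan-2-yl]-4-(1,3-dioxolan-2-yl)-3-methylbut-2-enal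
Product: 10 (4S,5Z)-5-[(2S)-5-[(tert-butyldimethylsilyl)oxy]pentan-2-yl]-7-(1,3-dioxolan-2-yl)-6-methylhepta-1,2,5-trien-4-ol
Conditions: N,N'-[(1S,2S)-1,2-diphenylethane-1,2-diyl]bis(4-methylbenzenesulfonamide), BBr3, CH2Cl2, 0 → 20 °C, evaporate; allenyl-SnBu3, CH2Cl2, 20 °C; then 9, −78 °C; pH 7 buffer
Reagents that add atoms: allenyltributylstannane, C=C=C[Sn](CCCC)(CCCC)CCCC
Why: Corey-type asymmetric allenylation; the chiral B-propargyl diazaborolidine adds by SE2' through a closed six-membered transition state to the Si face of the aldehyde, giving the (S)-carbinol that is C-4 of the target.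

Step 8
Reactants: 10 (4S,5Z)-5-[(2S)-5-[(tert-butyldimethylsilyl)oxy]pentan-2-yl]-7-(1,3-dioxolan-2-yl)-6-methylhepta-1,2,5-trien-4-ol; 11 (2R)-2-methylbutanoic acid
Product: 12 (4S,5Z)-5-[(2S)-5-[(tert-butyldimethylsilyl)oxy]pentan-2-yl]-7-(1,3-dioxolan-2-yl)-6-methylhepta-1,2,5-trien-4-yl (2R)-2-methylbutanoate
Conditions: 11 (1.5 equiv), DCC, DMAP (0.3 equiv), CH2Cl2, 0 → 20 °C
Reagents that add atoms: none
Why: Steglich esterification by acyl transfer leaves both the carbinol centre and the α-centre of the acid unchanged, and the ester blocks lactol formation in the next step.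

Step 9
Reactants: 12 (4S,5Z)-5-[(2S)-5-[(tert-butyldimethylsilyl)oxy]pentan-2-yl]-7-(1,3-dioxolan-2-yl)-6-methylhepta-1,2,5-trien-4-yl (2R)-2-methylbutanoate
Product: 13 (3Z,5S)-4-[(2S)-5-[(tert-butyldimethylsilyl)oxy]pentan-2-yl]-3-methyl-1-oxoocta-3,6,7-trien-5-yl (2R)-2-methylbutanoate
Conditions: Et3SiOTf (2 equiv), 2,4,6-collidine (3 equiv), CH2Cl2, 0 °C; then H2O; used directly
Reagents that add atoms: water, O
Why: Chemoselective acetal cleavage through a collidinium intermediate that water hydrolyses; the base-buffered, non-aqueous-acid conditions spare the silyl ether, the doubly allylic ester and the allene and do not conjugate the β,γ-unsaturated aldehyde.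

Step 10
Reactants: 13 (3Z,5S)-4-[(2S)-5-[(tert-butyldimethylsilyl)oxy]pentan-2-yl]-3-methyl-1-oxoocta-3,6,7-trien-5-yl (2R)-2-methylbutanoate
Product: 14 (3aR,4S,7aR)-5-[(2S)-5-[(tert-butyldimethylsilyl)oxy]pentan-2-yl]-6-methyl-3-methylidene-2-oxo-2,3,3a,4,7,7a-hexahydro-1-benzofuran-4-yl (2R)-2-methylbutanoate
Conditions: Ru3(CO)12 (3 mol %), CO (20 atm), 1,4-dioxane, 110 °C
Reagents that add atoms: carbon monoxide, [C-]#[O+]
Why: Intramolecular hetero-Pauson–Khand [2+2+1] cyclocarbonylation of an allenyl aldehyde; oxidative cyclisation of C=O with the internal allene π-bond on ruthenium forms C-3a–C-7a as a cis-fused oxametallacycle, with the C-4 ester expected anti to the metal-bearing face and hence trans to C-3, and CO insertion with reductive elimination closes the α-methylene lactone.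

Step 11
Reactants: 14 (3aR,4S,7aR)-5-[(2S)-5-[(tert-butyldimethylsilyl)oxy]pentan-2-yl]-6-methyl-3-methylidene-2-oxo-2,3,3a,4,7,7a-hexahydro-1-benzofuran-4-yl (2R)-2-methylbutanoate
Product: 15 (3aR,4S,7aR)-5-[(2S)-5-hydroxypentan-2-yl]-6-methyl-3-methylidene-2-oxo-2,3,3a,4,7,7a-hexahydro-1-benzofuran-4-yl (2R)-2-methylbutanoate
Conditions: HF·pyridine, pyridine, THF, 0 → 20 °C
Reagents that add atoms: none
Why: Buffered fluoride desilylation of the primary silyl ether; the conditions are non-basic, so the α-methylene lactone and the secondary ester are not attacked and no stereocentre is touched.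

## Compound list

1 | methyl (E)-but-2-enoate | C/C=C/C(=O)OC | starting material
2 | (3-bromopropoxy)(tert-butyl)dimethylsilane | BrCCCO[Si](C)(C)C(C)(C)C | starting material
3 | {3-[(tert-butyldimethylsilyl)oxy]propyl}magnesium bromide | Br[Mg]CCCO[Si](C)(C)C(C)(C)C | intermediate
4 | methyl (3S)-6-[(tert-butyldimethylsilyl)oxy]-3-methylhexanoate | COC(=O)C[C@@H](C)CCCO[Si](C)(C)C(C)(C)C | intermediate
5 | methyl (3S)-2-acetyl-6-[(tert-butyldimethylsilyl)oxy]-3-methylhexanoate (C-2 epimers) | COC(=O)C(C(C)=O)[C@@H](C)CCCO[Si](C)(C)C(C)(C)C | intermediate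
6 | methyl (2Z)-2-[(2S)-5-[(tert-butyldimethylsilyl)oxy]pentan-2-yl]-3-{[(trifluoromethyl)sulfonyl]oxy}but-2-enoate | COC(=O)/C([C@@H](C)CCCO[Si](C)(C)C(C)(C)C)=C(/C)OS(=O)(=O)C(F)(F)F | intermediate
7 | methyl (2Z)-2-[(2S)-5-[(tert-butyldimethylsilyl)oxy]pentan-2-yl]-4-(1,3-dioxolan-2-yl)-3-methylbut-2-enoate | COC(=O)/C([C@@H](C)CCCO[Si](C)(C)C(C)(C)C)=C(/C)CC1OCCO1 | intermediate
8 | (2Z)-2-[(2S)-5-[(tert-butyldimethylsilyl)oxy]pentan-2-yl]-4-(1,3-dioxolan-2-yl)-3-methylbut-2-en-1-ol | OC/C([C@@H](C)CCCO[Si](C)(C)C(C)(C)C)=C(/C)CC1OCCO1 | intermediate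
9 | (2Z)-2-[(2S)-5-[(tert-butyldimethylsilyl)oxy]pentan-2-yl]-4-(1,3-dioxolan-2-yl)-3-methylbut-2-enal | O=C/C([C@@H](C)CCCO[Si](C)(C)C(C)(C)C)=C(/C)CC1OCCO1 | intermediate
10 | (4S,5Z)-5-[(2S)-5-[(tert-butyldimethylsilyl)oxy]pentan-2-yl]-7-(1,3-dioxolan-2-yl)-6-methylhepta-1,2,5-trien-4-ol | C=C=C[C@H](O)/C([C@@H](C)CCCO[Si](C)(C)C(C)(C)C)=C(/C)CC1OCCO1 | intermediate
11 | (2R)-2-methylbutanoic acid | CC[C@@H](C)C(=O)O | starting material
12 | (4S,5Z)-5-[(2S)-5-[(tert-butyldimethylsilyl)oxy]pentan-2-yl]-7-(1,3-dioxolan-2-yl)-6-methylhepta-1,2,5-trien-4-yl (2R)-2-methylbutanoate | C=C=C[C@H](OC(=O)[C@H](C)CC)/C([C@@H](C)CCCO[Si](C)(C)C(C)(C)C)=C(/C)CC1OCCO1 | intermediate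
13 | (3Z,5S)-4-[(2S)-5-[(tert-butyldimethylsilyl)oxy]pentan-2-yl]-3-methyl-1-oxoocta-3,6,7-trien-5-yl (2R)-2-methylbutanoate | C=C=C[C@H](OC(=O)[C@H](C)CC)/C([C@@H](C)CCCO[Si](C)(C)C(C)(C)C)=C(/C)CC=O | intermediate
14 | (3aR,4S,7aR)-5-[(2S)-5-[(tert-butyldimethylsilyl)oxy]pentan-2-yl]-6-methyl-3-methylidene-2-oxo-2,3,3a,4,7,7a-hexahydro-1-benzofuran-4-yl (2R)-2-methylbutanoate | C=C1C(=O)O[C@@H]2CC(C)=C([C@@H](C)CCCO[Si](C)(C)C(C)(C)C)[C@@H](OC(=O)[C@H](C)CC)[C@H]12 | intermediate
15 | (3aR,4S,7aR)-5-[(2S)-5-hydroxypentan-2-yl]-6-methyl-3-methylidene-2-oxo-2,3,3a,4,7,7a-hexahydro-1-benzofuran-4-yl (2R)-2-methylbutanoate | C=C1C(=O)O[C@@H]2CC(C)=C([C@@H](C)CCCO)[C@@H](OC(=O)[C@H](C)CC)[C@H]12 | target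

## Step count and main risks

Total steps: 11. Longest linear sequence: 11 (1 → 15; 2 and 11 enter at steps 1 and 8).

**Step 10 (most likely to fail).** The β,γ-unsaturated aldehyde may conjugate at 110 °C, ruthenium may ionise the doubly allylic ester, and the facial control by C-4 is a prediction, not a precedent on this substrate. The fallback sets out from 13 and comes back at 14, forming the rings one after the other with boron. Diboration of the terminal allene double bond (B2pin2, Pt(dba)2, PCy3, toluene, 50 °C) gives a 2-boryl allylboronate. This adds through its γ-carbon to the aldehyde in a closed six-membered transition state and, after work-up, gives the carbocyclic cis-hydroxy alkenylboronate (1S,5R,6R)-5-hydroxy-3-methyl-2-[(2S)-5-(silyloxy)pentan-2-yl]-6-[1-(pinacolboryl)ethenyl]cyclohex-2-en-1-yl (2R)-2-methylbutanoate F1. Iododeboronation (I2, NaOH, THF/H2O, 0 °C) gives the corresponding alkenyl iodide F2. Carbonylative lactonisation (Pd(PPh3)4, CO 1 atm, K2CO3, MeCN, 60 °C) then closes the α-methylene lactone to 14.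

**Step 7.** The tetrasubstituted enal is hindered, and the sense and level of induction are extrapolated from simpler aldehydes. The fallback sets out from 9 and comes back at 10. Ethynylmagnesium bromide (THF, −78 °C) gives the racemic alkynol F3. MnO2 oxidises it to the ynone F4. Transfer hydrogenation with RuCl(p-cymene)[(R,R)-TsDPEN] in i-PrOH sets the carbinol centre in the (S)-alkynol F5. Crabbé homologation of the terminal alkyne (paraformaldehyde, CuI, Cy2NH, dioxane, reflux) then gives 10.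

**Step 4.** The triflate is tetrasubstituted and the alkylzinc carries β-oxygens, so transmetallation may be slow and β-elimination may compete. The fallback sets out from 4 and comes back at 7 by reversing the order in which the two alkene substituents arrive. The lithium enolate of 4 is acylated with N-methoxy-N-methyl-2-(1,3-dioxolan-2-yl)acetamide to the β-keto ester F6. Non-chelating triflation (aq. Me4NOH, Tf2O, toluene, 5 °C) gives the (E)-enol triflate F7. Coupling with MeMgBr (Fe(acac)3 5 mol %, THF/NMP, −30 °C) delivers the methyl group with retention and gives 7.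

## Further compounds

F1 | step 10 | (1S,5R,6R)-2-[(2S)-5-[(tert-butyldimethylsilyl)oxy]pentan-2-yl]-5-hydroxy-3-methyl-6-[1-(4,4,5,5-tetramethyl-1,3,2-dioxaborolan-2-yl)ethenyl]cyclohex-2-en-1-yl (2R)-2-methylbutanoate | O[C@@H]1CC(C)=C([C@@H](C)CCCO[Si](C)(C)C(C)(C)C)[C@@H](OC(=O)[C@H](C)CC)[C@@H]1C(=C)B1OC(C)(C)C(C)(C)O1
F2 | step 10 | (1S,5R,6R)-2-[(2S)-5-[(tert-butyldimethylsilyl)oxy]pentan-2-yl]-5-hydroxy-6-(1-iodoethenyl)-3-methylcyclohex-2-en-1-yl (2R)-2-methylbutanoate | O[C@@H]1CC(C)=C([C@@H](C)CCCO[Si](C)(C)C(C)(C)C)[C@@H](OC(=O)[C@H](C)CC)[C@@H]1C(I)=C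
F3 | step 7 | (4Z)-4-[(2S)-5-[(tert-butyldimethylsilyl)oxy]pentan-2-yl]-6-(1,3-dioxolan-2-yl)-5-methylhex-4-en-1-yn-3-ol, racemic at C-3 | C#CC(O)/C([C@@H](C)CCCO[Si](C)(C)C(C)(C)C)=C(/C)CC1OCCO1
F4 | step 7 | (4Z)-4-[(2S)-5-[(tert-butyldimethylsilyl)oxy]pentan-2-yl]-6-(1,3-dioxolan-2-yl)-5-methylhex-4-en-1-yn-3-one | C#CC(=O)/C([C@@H](C)CCCO[Si](C)(C)C(C)(C)C)=C(/C)CC1OCCO1
F5 | step 7 | (3S,4Z)-4-[(2S)-5-[(tert-butyldimethylsilyl)oxy]pentan-2-yl]-6-(1,3-dioxolan-2-yl)-5-methylhex-4-en-1-yn-3-ol | C#C[C@H](O)/C([C@@H](C)CCCO[Si](C)(C)C(C)(C)C)=C(/C)CC1OCCO1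
F6 | step 4 | methyl (3S)-6-[(tert-butyldimethylsilyl)oxy]-2-[(1,3-dioxolan-2-yl)acetyl]-3-methylhexanoate (C-2 epimers) | COC(=O)C(C(=O)CC1OCCO1)[C@@H](C)CCCO[Si](C)(C)C(C)(C)C
F7 | step 4 | methyl (2E)-2-[(2S)-5-[(tert-butyldimethylsilyl)oxy]pentan-2-yl]-4-(1,3-dioxolan-2-yl)-3-{[(trifluoromethyl)sulfonyl]oxy}but-2-enoate | COC(=O)/C([C@@H](C)CCCO[Si](C)(C)C(C)(C)C)=C(/OS(=O)(=O)C(F)(F)F)CC1OCCO1
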